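I decide to count chains by the pre-initiator and not by the transfer agent, and to treat chain length as a ratio: the fraction of the monomer charge in chains, divided by the fraction of that charge that has begun chains. The readings show the numerator but not the denominator, so this choice is my guess.

common to all: free monomer 0.10 M; pre-initiator 0.5 mol%
- midnight: transfer agent 0.0050 M; run made earlier
- south: transfer agent 0.0100 M; time 30 h
- east: transfer agent 0.0100 M; time 10 h

midnight run (percent of the free monomer charged)

| time / h | monomer in chains / % | free monomer / % |
|---|---|---|
| 2.00 | 1 | 95 |
| 4.00 | 2 | 97 |
| 5.00 | 6 | 93 |
| 8.00 | 18 | 78 |
| 10.0 | 30 | 72 |

(each reading ± 2 percentage points)

* which of the two ends with the longer chains by the average number of monomer units in a chain (chains begun, living or dead) ("neither" if they lie within 10%) (south / east / neither)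
* average number of monomer units in a chain (chains begun, living or dead) at the end, south
* average number of monomer units in a chain (chains begun, living or dead) at the end, east

- the average divides the monomer in chains by the number of chains begun, living and dead together
- the earlier runs were read with a standard deviation of 2 percentage points
- the earlier runs do not show the number of chains; that part of a forecast is a guess
- no earlier run changes the charge of transfer agent; that part of a forecast is a guess

In the midnight run the fraction in chains is 2% at 4.00 h, no more than the scatter, and then it climbs to 30% at 10.0 h. Between the last two readings I take the logarithm of the ratio of monomer not yet in chains, divided by the interval, and read 0.0791 h⁻¹. This is a pseudo-first-order rate constant: the rate per free monomer, which counts the living ends present at that moment.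

How does it drift? Pre-initiator may add living ends and transfer agent may remove them, and the readings cannot separate the two, so I hold the constant level. I also guess that the larger charge of transfer agent barely changes it. East then stands near the midnight fraction at 10 h, and south reaches 85.6% at 30 h.

For the denominator, I take one chain per pre-initiator as the ceiling. East then gives 60.0, the floor length: the fraction of the monomer charge in chains divided by the loading of pre-initiator, which is the average length if every pre-initiator charged has begun one chain. South's floor is 171, more than east's. The delayed rise suggests slow release of pre-initiator, so I expect both lengths above their floors, and south the longer.

The forecast counts chains at “about one per transfer agent” and names south, with 8 for south and 3.3 for east, lengths below my floors.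

The simulation gives south, with 298 for south and 204 for east.

    pre-initiator → initiator (k = 1.10 × 10⁻⁵ s⁻¹)
    living end + transfer agent → dead chain (kL = 7.20 × 10⁻⁴ L mol⁻¹ s⁻¹)
    free monomer + initiator → living end + monomer in chains (k = 0.00230 L mol⁻¹ s⁻¹)
    free monomer + living end → monomer in chains + living end, rate k4*[living end]*[free monomer] (k = 0.150 L mol⁻¹ s⁻¹)

South is longer because of the difference in time: east, with that difference removed, goes from 204 to 298. The floor reckoned from the fraction in chains that each flask reaches, divided by the length, is the fraction of the pre-initiator charge that has begun chains, 0.283 in east and 0.600 in south. In the neighbour flask, east with 0.85 mol% of pre-initiator, the floor is 51.1 and the length 185, so that fraction is 0.276, with 32.7% of its pre-initiator spent.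

The data come from a simulation with constants of no real substance; noise was put on by code.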